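Compound numbers are those of the steps and of the compound list below. Locants follow the carbon chain of the target: C1 (acetoxy methine), C2, C3 (methyl and acetoxy), C4, C5 (ring-fusion methine), C6, C7 (ketone), C8=C9, C10, C11, N12, C13–C15, C16 (quaternary).

## Analysis of the target

Target 34 is built from cyclohexane ring A (C1–C5, C16), cyclopentanone ring B (C5–C8, C16) and the nine-membered azacycle ring C (C8–C11, N12, C13–C16). Rings A and B share the C5–C16 bond as a cis-hydrindane. Ring C is annulated on the C8–C16 bond, and its only double bond, C8=C9, is exocyclic to ring B and conjugated with the C7 ketone (ring-cis, E by the sequence rule). The four stereocentres are 1S, 3S, 5S and 16S: both acetoxy groups, the C5–C6 bond and the C16–C8 bond lie on one face of ring A, while the C3 methyl group, C5–H and C15 lie on the other, so ring A can hold both acetates and C6 equatorial. C16 is the critical centre, because it is quaternary, belongs to all three rings and is flanked by the oxygenated C1. The free secondary amine beside an enone and two esters, the tertiary C3 acetate and the exocyclic enone are all sensitive, which argues for releasing amine and enone at the very end. The synthesis is hard because a quaternary carbon must be made at the junction of a congested bicycle and a medium ring, and a nine-membered ring is difficult to close late on such a core. The strategy rests on one feature: C16 carries the oxygenated C1 on one side and C8 on the other, with C7 oxygenated next to C8, which is the pattern left when a C7 oxocarbenium ion adds to a C8=C16 alkene and C5 then shifts from C1 to C16.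

## Retrosynthetic reasoning

**34 from 33.** The last bond cut is the N12–carbonyl bond of a carbamate. A free amine cannot survive the acylations, the oxidation and the palladium step that precede it, and an amine next to an enone is best made once, at the end. The tert-butyl carbamate of 33 is chosen because its removal needs no reductant (enone), no nucleophile (enone, acetates) and no strong base. The forward step only has to spare the tertiary acetate.

**33 from 31 through 32.** The C8=C9 double bond is traced back to saturated ketone 31 by way of its silyl enol ether 32, that is, by removal of hydrogen from C8 and C9. Cutting here, and not closing ring C at the enone, keeps the medium ring intact throughout. Because C16 is quaternary, an enolate equivalent placed at C8 can only eliminate toward C9. The forward steps must place the enol ether on the C8 side of C7.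

**31 back to 25.** No skeletal bond is cut; the order of events is what matters.
- The C7 ketone comes from alcohol 30 and this from benzyl ether 29.
- Both acetates come from diol 28 in one acylation while the C7 oxygen is still benzylated, which tells the three oxygens apart.
- Diol 28 comes from silyl ether 27, the carbamate from amine 26, and both the amine and the C1 alcohol of 26 from 25 by a single electron-transfer reduction.
- Nitrogen carries a tosyl group up to 25 because it has no acidic C–H next to sulfur and withstands organolithium and Lewis acid chemistry. A 2-(trimethylsilyl)ethanesulfonyl group would allow fluoride cleavage at the end, but its C–H bonds next to sulfur are at risk when alkenyllithium 19 is made.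
- C3 carries a tertiary silyl ether and not a benzyl ether, because it cannot ionise under the Lewis acid of the key step and can be put on β-hydroxy ketone 3 without base.

**25 from 22 (key disconnection).** The bonds C7–C8 and C5–C16 are cut, with C5 returned to C1. This removes ring B, shrinks ring A to a cyclopentane and leaves the azacycle as a plain alkenyl substituent. The cut is made here because it creates the quaternary C16 in the same event that joins the three rings, and because the C16 configuration is then relayed from C5 through a cyclic transition state. In the forward direction the acetal of 22 must ionise to 23, the alkene must attack through C8 to give cation 24, and C5 must migrate before the medium-ring cation finds another outlet.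

**22 from 18 and 12.** The C1–C16 bond is cut to give an alkenyl nucleophile (19, 20) from vinyl bromide 18 and ketone 12, followed by silylation of alcohol 21. This is the most convergent cut, since each partner holds about half of the carbons. The addition must avoid enolisation of 12 and take place anti to the C5 side chain.

**18 from 13 and 14.** The vinyl bromide comes from symmetric alkene 16 by halogenation and dehydrohalogenation through 17. The ring comes from diene 15 by ring-closing metathesis, and 15 from sulfonamide 13 and two molecules of bromide 14. The medium ring is thus closed on an unsubstituted chain, and the symmetry of 16 removes any regiochemical question in the metathesis.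

**12 from 6 and 7.** The C5–C6 bond is cut: the acetal arm of 12 comes from aldehyde 11, and this from the allyl group of 9, introduced with allyl bromide 7 on azaenolate 8 of hydrazone 6. A chiral hydrazone is used because the C3 centre is too remote to control C5 reliably, and C5 must be cis to the C3 oxygen. Release of the ketone and cleavage of the alkene are merged in one oxidative step through ozonide 10.

**6 from 1 and 5.** Hydrazone 6 comes from ketone 4 and hydrazine 5, 4 from alcohol 3, and 3 from enone 1 by cutting the C3–O bond (conjugate borylation to 2, then oxidation). This sets the absolute configuration of the route in the first step with a catalyst.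

## Alternatives that were turned down

**Alternative 1:** Ring A is opened at C1–C16 and C4–C5, a Diels–Alder retron. In the forward step a chiral copper bis(oxazoline) Lewis acid binds 2-carbomethoxycyclopent-2-enone A3 and directs 1-silyloxy-3-methylbutadiene A2 onto it, giving cis-hydrindenone A1.
- For it: one catalytic enantioselective step creates C1, C5 and the quaternary C16 with the cis fusion from two simple partners. On absolute control of C16 it is stronger than the chosen route, where C16 is relayed from C5.
- Against it: A1 has its ketone on C8 and not C7, a one-carbon ester on C16 where the three-carbon C15–C13 arm is needed, and a C2=C3 alkene where the tertiary C3 acetate must stand. Carbonyl relocation, ester homologation and a face-selective hydration at C3 all remain. Above all, the nine-membered ring must still be closed between the neopentyl positions C8 and C16 of a finished bicycle.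
- Comparison: the hardest operation is left to the end and the step count after the key step is higher. The chosen strategy gives up direct catalytic control of C16 but brings the azacycle in ready-made and forms C16 while the rings are joined.

**Alternative 2:** Ring C is opened at C8–C9. A divalent samarium reductant converts the C8 gem-dichloride of aldehyde A5 into a samarium enolate, which adds to the C9 aldehyde; a second reduction expels the β-oxygen and gives A4, identical with 33.
- For it: ring C and the enone are formed together, and the position of the double bond is fixed by the bonds formed. On this point it is stronger than the chosen route, which depends on the direction of enolisation in step 20.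
- Against it: a nine-membered ring is closed by an aldol-type addition of a fully substituted enolate next to quaternary C16, which is disfavoured by ring strain and entropy and needs high dilution. The quaternary C16 with its aminopropyl arm has to be built by separate chemistry, so the central problem is moved and not solved. A gem-dichloride must be placed on the hindered C8, a free aldehyde carried late, and the alkene geometry is not controlled by the mechanism.
- Comparison: the endgame is shorter, but the risk lies in a late medium-ring closure on the full core. The chosen strategy has a longer endgame but forms ring C on a simple chain at the start.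

**Alternative 3:** Ring C is opened at C10–C11 and contracted to a piperidine. A copper carbenoid from a diazoacetate is captured by the tertiary amine of fused 2-vinylpiperidine A7, and the ammonium ylide undergoes a [2,3] shift (C10–C11 formed, N–C8 broken) to give azonane A6.
- For it: the medium ring arises by three-atom ring expansion of an easily made six-membered ring, and the double bond is placed at C8=C9 by the mechanism. For forming the nine-membered ring itself this is as strong as, or stronger than, metathesis.
- Against it: A7 needs a fully substituted C8 bearing nitrogen and a vinyl group next to quaternary C16. The ylide must form on the nitrogen face cis to the vinyl group, and a [1,2] shift competes. The alkene geometry from the five-membered transition state is not assured to be ring-cis. A6 also carries an extra C11 ester, a C7 methylene that needs a selective allylic oxidation in the presence of the C10 methylene, and an N-benzyl group that cannot be removed by hydrogenolysis next to the alkene.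
- Comparison: three clean-up operations follow on the complete skeleton, and the congested amine has to be made first. The chosen strategy forms the medium ring away from the core and needs no extra carbon to be removed.

Key step: step 13

Assumption: the sense of induction of the bisphosphine in step 1 is not derived here; the ligand antipode that gives (S)-3 is meant, and both antipodes are available.

## Route

Step 1
Reactants: 1 3-methylcyclopent-2-en-1-one
Product: 3 (S)-3-hydroxy-3-methylcyclopentan-1-one, via boronate 2 (not isolated)
Conditions: B2pin2, Cu(MeCN)4PF6 (cat.), QuinoxP* (cat., antipode giving S), LiOtBu (cat.), MeOH, DMSO, rt; then NaBO3·4H2O, THF–H2O, 0 °C to rt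
Reagents that add atoms: bis(pinacolato)diboron, CC1(C)OB(OC1(C)C)B2OC(C)(C)C(C)(C)O2 (boryl group of 2); sodium perborate, [Na+].[O-]OB=O (hydroxyl oxygen of 3)
Why: Copper-catalysed enantioselective conjugate borylation of a β-substituted cyclic enone; the chiral bisphosphine–copper boryl species adds to one enantiotopic face of C3 and sets the tetrasubstituted centre as boronate 2. Perborate oxidation replaces boron by oxygen with retention, so the oxygen of the later C3 acetate is installed with its absolute configuration in the first step.

Step 2
Reactants: 3 (S)-3-hydroxy-3-methylcyclopentan-1-one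
Product: 4 (S)-3-(tert-butyldimethylsilyloxy)-3-methylcyclopentan-1-one
Conditions: TBSOTf, 2,6-lutidine, CH2Cl2, −78 to 0 °C
Reagents that add atoms: tert-butyldimethylsilyl trifluoromethanesulfonate, CC(C)(C)[Si](C)(C)OS(=O)(=O)C(F)(F)F
Why: Silylation with a silyl triflate and a hindered pyridine base avoids the alkoxide that would trigger retro-aldol cleavage or dehydration of the β-hydroxy ketone. The tertiary silyl ether resists LiN(iPr)2, organocerium reagents and SnCl4 and cannot serve as a cation source.

Step 3
Reactants: 4 (S)-3-(tert-butyldimethylsilyloxy)-3-methylcyclopentan-1-one; 5 (S)-1-amino-2-(methoxymethyl)pyrrolidine (SAMP)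
Product: 6 (S)-N-[(S)-3-(tert-butyldimethylsilyloxy)-3-methylcyclopentylidene]-2-(methoxymethyl)pyrrolidin-1-amine
Conditions: 5 (1.1 equiv), neat, 60 °C
Reagents that add atoms: none
Why: Condensation of the ketone with the chiral hydrazine gives the hydrazone. It attaches the auxiliary that will control C5 and masks the carbonyl, so the β-silyloxy group is not eliminated under the strong base of the next step.

Step 4
Reactants: 6 SAMP hydrazone of 4; 7 allyl bromide
Product: 9 (S)-N-[(2R,4S)-2-allyl-4-(tert-butyldimethylsilyloxy)-4-methylcyclopentylidene]-2-(methoxymethyl)pyrrolidin-1-amine, via lithium azaenolate 8 (not isolated)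
Conditions: LiN(iPr)2, THF, 0 °C; then 7, −95 to −78 °C
Reagents that add atoms: lithium diisopropylamide, [Li+].CC(C)[N-]C(C)C (lithium of 8)
Why: Enders SAMP hydrazone alkylation; deprotonation occurs at the less hindered C5 methylene (C2 is neopentyl, next to quaternary C3). The chelated azaenolate 8 is alkylated on the face set by the auxiliary, which for SAMP places the allyl group cis to the C3 silyloxy group (2R in 9). Reagent control by the auxiliary should override the weak bias of the remote C3 substituents.

Step 5
Reactants: 9 allylated SAMP hydrazone
Product: 11 2-[(1S,4S)-4-(tert-butyldimethylsilyloxy)-4-methyl-2-oxocyclopentyl]acetaldehyde, via ozonide 10 (not isolated)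
Conditions: O3, CH2Cl2, −78 °C; then Me2S, −78 °C to rt
Reagents that add atoms: ozone, [O-][O+]=O
Why: Ozonolysis cleaves the C=N bond of the hydrazone to the ketone (the auxiliary leaves as its N-nitroso derivative, to be handled as a carcinogen) and turns the terminal alkene into ozonide 10, which dimethyl sulfide reduces to the aldehyde. These neutral, cold conditions are the standard racemisation-free release of α-branched ketones from such hydrazones, so C5 is kept.

Step 6
Reactants: 11 keto aldehyde
Product: 12 (2S,4S)-2-[2,2-bis(benzyloxy)ethyl]-4-(tert-butyldimethylsilyloxy)-4-methylcyclopentan-1-one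
Conditions: BnOSiMe3 (2.2 equiv), TMSOTf (5 mol%), CH2Cl2, −78 °C; pyridine quench
Reagents that add atoms: benzyloxytrimethylsilane, C[Si](C)(C)OCc1ccccc1
Why: Silyl-triflate-catalysed acetalisation with the silyl ether of the alcohol converts the aldehyde far faster than the α-branched ketone at −78 °C, without protic acid or water, so C5 is not epimerised and the silyl ether stays. Benzyl is chosen so that the C7 oxygen left after the key step can be freed by hydrogenolysis.

Step 7
Reactants: 13 4-methylbenzenesulfonamide; 14 5-bromopent-1-ene
Product: 15 4-methyl-N,N-di(pent-4-en-1-yl)benzenesulfonamide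
Conditions: 14 (2.3 equiv), K2CO3, DMF, 70 °C
Reagents that add atoms: none
Why: Double N-alkylation of a primary sulfonamide with a primary bromide under carbonate base. The tosyl group makes nitrogen non-basic for metathesis and bromination and has no acidic C–H next to sulfur, which matters in step 11.

Step 8
Reactants: 15 N,N-di(pent-4-enyl) sulfonamide
Product: 16 (Z)-1-(4-methylbenzenesulfonyl)-2,3,4,7,8,9-hexahydro-1H-azonine
Conditions: second-generation Grubbs catalyst RuCl2(=CHPh)(H2IMes)(PCy3) (5 mol%), CH2Cl2 (0.002 M), 40 °C
Reagents that add atoms: none
Why: Ring-closing metathesis of an N-sulfonyl diene at high dilution with loss of ethene. The nine-membered ring accommodates the cis double bond best, so the Z alkene is expected, and the symmetry of 15 leaves no regiochemical question.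

Step 9
Reactants: 16 (Z)-azonine
Product: 17 trans-5,6-dibromo-1-(4-methylbenzenesulfonyl)azonane (racemic, 5R*,6R*)
Conditions: Br2, CH2Cl2, −78 °C
Reagents that add atoms: bromine, BrBr
Why: Electrophilic anti addition of bromine to the cis alkene in a non-polar solvent at low temperature gives the trans vicinal dibromide. The sulfonamide nitrogen is too weak a nucleophile to open the bromonium ion across the ring.

Step 10
Reactants: 17 trans-dibromide
Product: 18 (E)-5-bromo-1-(4-methylbenzenesulfonyl)-2,3,4,7,8,9-hexahydro-1H-azonine (ring-cis double bond)
Conditions: KOtBu, THF, 0 °C to rt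
Reagents that add atoms: none
Why: Dehydrobromination of a vicinal dibromide with KOtBu is the standard route from medium-ring cis-cycloalkenes to 1-bromocycloalkenes. The proton geminal to bromine is the most acidic, so the vinyl bromide and not the allylic bromide is expected, and because 16 is symmetric both directions of elimination give the same compound.

Step 11
Reactants: 18 vinyl bromide; 12 acetal ketone
Product: 21 (1S,2S,4S)-2-[2,2-bis(benzyloxy)ethyl]-4-(tert-butyldimethylsilyloxy)-4-methyl-1-[(E)-1-(4-methylbenzenesulfonyl)-2,3,4,7,8,9-hexahydro-1H-azonin-5-yl]cyclopentan-1-ol, via alkenyllithium 19 (not isolated), via alkenylcerium dichloride 20 (not isolated)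
Conditions: 18, t-BuLi (2.05 equiv), THF, −78 °C; anhydrous CeCl3, THF, −78 °C; then 12, −78 °C; aq. NH4Cl
Reagents that add atoms: tert-butyllithium, [Li]C(C)(C)C (lithium of 19); cerium trichloride, Cl[Ce](Cl)Cl (CeCl2 unit of 20)
Why: Bromine–lithium exchange with retention of alkene geometry gives 19, and transmetallation to the weakly basic, oxophilic organocerium reagent 20 suppresses enolisation of 12 and β-elimination of the silyloxy group. 1,2-Addition occurs on the ketone face opposite to the C5 side chain and the C3 silyloxy group, which share the other face. The new carbinol centre is lost again in step 13, but the trans relation of alkenyl group and side chain is what the chair transition state of the key step requires.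

Step 12
Reactants: 21 tertiary allylic alcohol
Product: 22 triethylsilyl ether of 21, (1S,2S,4S)
Conditions: KN(SiMe3)2, THF, −78 °C; Et3SiCl, −78 to 0 °C
Reagents that add atoms: chlorotriethylsilane, CC[Si](Cl)(CC)CC
Why: Silylation of the hindered tertiary alkoxide with the silyl chloride. The alkoxide route is preferred to a silyl triflate with a pyridine base, which could attack the dibenzyl acetal, and the triethylsilyl ether later serves as the electron-releasing group that ends the pinacol shift.

Step 13
Reactants: 22 silyl ether acetal
Product: 25 tricyclic C1 ketone, (3S,5R,7R,8R,16S): C3 tert-butyldimethylsilyloxy, C7 benzyloxy, N12 tosyl, rings A and B cis-fused, via oxocarbenium ion 23 (not isolated), via tertiary carbocation 24 (not isolated)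
Conditions: SnCl4 (2.5 equiv), CH2Cl2, −78 to −23 °C; Et3N, then aq. NaHCO3
Reagents that add atoms: none
Why: SnCl4 ionises the dibenzyl acetal selectively (the silyl ethers are poorer Lewis bases and cannot give stabilised cations) to the E-oxocarbenium ion 23, whose C7 is attacked by alkene carbon C8, so the charge develops at the tertiary C16 next to the silyloxy carbon (cation 24). The C1–C5 bond of 24 lies nearly parallel to the vacant p orbital at C16, and its shift from C1 to C16, driven by formation of the C1 carbonyl as the triethylsilyl group passes to the benzyloxide, gives 25; this is the Prins–pinacol ring-enlarging cyclopentane annulation known for 1-alkenylcycloalkanol silyl ethers with acetal side chains, of which the nine-membered alkenyl partner is an untested member. The first closure forms a six-membered ring (C1, C5, C6, C7, C8, C16), endo with respect to the alkene and exo with respect to the C=O+ bond, and the shift then contracts it to five-membered ring B and enlarges the cyclopentane to six-membered ring A. Because alkenyl group and side chain are trans on the cyclopentane, the transition state is a chair trans-fused to it with C2 and C4 equatorial, which exposes only one face of the alkene. Both new bonds (C7–C8 and C5–C16) are therefore made on the same alkene face and the migrating carbon keeps its configuration, which fixes C16 as 16S with C15 on the side of C5–H, the cis fusion of the target. C8 follows from the ring-cis alkene geometry and C7 from the equatorial benzyloxy group of the E-oxocarbenium ion; both centres are removed later. The step needs attack at C8 and not C16, secured by the trisubstituted alkene (tertiary against secondary cation), and migration of C5 and not C2, secured by the alignment of the ring bond and the better migrating ability of the secondary carbon. The shift must also outrun transannular hydride transfer and proton loss in the medium ring, which the adjacent silyloxy group should ensure.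

Step 14
Reactants: 25 tricyclic ketone
Product: 26 amino alcohol, (1S,3S,5R,7R,8R,16S): C1 equatorial OH, N12–H, C3 silyloxy, C7 benzyloxy
Conditions: SmI2 (excess), pyrrolidine, H2O, THF, rt
Reagents that add atoms: none
Why: Single-electron reduction by SmI2 activated with amine and water does two jobs: it cleaves the N–S bond of the arenesulfonamide and reduces the C1 ketone. The ketyl should hold its bulky samarium-bound oxygen equatorial, away from the axial C3 methyl group, so the equatorial 1S alcohol is expected; benzyl and silyl ethers are inert.

Step 15
Reactants: 26 amino alcohol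
Product: 27 N-tert-butoxycarbonyl derivative of 26
Conditions: Boc2O, Et3N, CH2Cl2, rt
Reagents that add atoms: di-tert-butyl dicarbonate, CC(C)(C)OC(=O)OC(=O)OC(C)(C)C
Why: Chemoselective carbamate formation at the secondary amine in the presence of the hindered neopentyl alcohol. The tert-butoxycarbonyl group replaces tosyl because acid can remove it at the end without touching the enone.

Step 16
Reactants: 27 silyl ether carbamate
Product: 28 C1,C3-diol, (1S,3S,5R,7R,8R,16S)
Conditions: Bu4NF, THF, 50 °C
Reagents that add atoms: none
Why: Fluoride cleaves the tertiary silyl ether through the strong Si–F bond. The step is placed after C1 is at the alcohol level, so no β-hydroxy ketone that could undergo retro-aldol opening of ring A is exposed to basic fluoride.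

Step 17
Reactants: 28 diol
Product: 29 C1,C3-diacetate, (1S,3S,5R,7R,8R,16S), C7 benzyloxy, N12 tert-butoxycarbonyl
Conditions: Ac2O, DMAP, Et3N, CH2Cl2, 40 °C
Reagents that add atoms: acetic anhydride, CC(=O)OC(C)=O
Why: DMAP-catalysed acylation (Steglich conditions) with excess anhydride acetylates the neopentyl secondary alcohol and, more slowly, the tertiary alcohol through the N-acetylpyridinium ion. Both target acetates are introduced in one operation while the C7 oxygen is still masked as its benzyl ether.

Step 18
Reactants: 29 benzyl ether diacetate
Product: 30 C7 alcohol, (1S,3S,5R,7R,8R,16S)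
Conditions: H2 (1 atm), Pd(OH)2/C, EtOAc, rt
Reagents that add atoms: none
Why: Hydrogenolysis of the benzyl ether; carbamate, esters and the saturated skeleton are inert. The hydrogenation is placed before the enone is introduced.

Step 19
Reactants: 30 C7 alcohol
Product: 31 C7 ketone, (1S,3S,5S,8R,16S)
Conditions: Dess–Martin periodinane, NaHCO3, CH2Cl2, rt
Reagents that add atoms: none
Why: Oxidation of the secondary alcohol with the hypervalent iodine reagent under buffered conditions that tolerate carbamate and acetates. The C7 stereocentre made in step 13 is erased here.

Step 20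
Reactants: 31 C7 ketone
Product: 32 C7 trimethylsilyl enol ether with C7=C8 double bond, (1S,3S,5S,16S)
Conditions: Me3SiCl, Et3N, DMF, 80 °C
Reagents that add atoms: chlorotrimethylsilane, C[Si](C)(C)Cl
Why: Silylation under equilibrating conditions (amine hydrochloride, heat) is expected to favour the more substituted C7=C8 enol ether over the C6=C7 isomer. This regiochemistry decides the direction of the dehydrogenation, and the C8 stereocentre is erased.

Step 21
Reactants: 32 silyl enol ether
Product: 33 N-tert-butoxycarbonyl enone, (1S,3S,5S,8E,16S)
Conditions: Pd(OAc)2 (1.1 equiv), MeCN, rt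
Reagents that add atoms: none
Why: Saegusa–Ito oxidation; divalent palladium forms the C8-bound palladium enolate, and β-hydride elimination can only use a C9 hydrogen because C16 is quaternary, which gives the exocyclic C8=C9 enone. The nine-membered ring should impose the ring-cis (E) geometry.

Step 22
Reactants: 33 N-tert-butoxycarbonyl enone
Product: 34 target, (1S,3S,5S,8E,16S)
Conditions: CF3CO2H, CH2Cl2, 0 °C; then aq. NaHCO3
Reagents that add atoms: none
Why: Acidolysis of the tert-butyl carbamate with loss of isobutene and CO2 in the cold. The tertiary C3 acetate should survive a short exposure because ionisation at C3 is slowed by the electron-withdrawing acetoxy group at C1, and mild neutralisation frees the amino enone last.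

## Compound list

1 | 3-methylcyclopent-2-en-1-one | CC1=CC(=O)CC1 | starting material
2 | (R)-3-methyl-3-(4,4,5,5-tetramethyl-1,3,2-dioxaborolan-2-yl)cyclopentan-1-one | O=C1C[C@@](C)(B2OC(C)(C)C(C)(C)O2)CC1 | intermediate
3 | (S)-3-hydroxy-3-methylcyclopentan-1-one | O=C1C[C@@](C)(O)CC1 | intermediate
4 | (S)-3-(tert-butyldimethylsilyloxy)-3-methylcyclopentan-1-one | O=C1C[C@@](C)(O[Si](C)(C)C(C)(C)C)CC1 | intermediate
5 | (S)-1-amino-2-(methoxymethyl)pyrrolidine (SAMP) | COC[C@@H]1CCCN1N | starting material
6 | SAMP hydrazone of 4 (C=N geometry not defined) | COC[C@@H]1CCCN1N=C2C[C@@](C)(O[Si](C)(C)C(C)(C)C)CC2 | intermediate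
7 | allyl bromide | C=CCBr | starting material
8 | lithium azaenolate of 6 (deprotonated at C5) | COC[C@@H]1CCCN1N([Li])C2=CC[C@](C)(O[Si](C)(C)C(C)(C)C)C2 | intermediate
9 | (2R,4S)-2-allyl SAMP hydrazone | COC[C@@H]1CCCN1N=C2C[C@@](C)(O[Si](C)(C)C(C)(C)C)C[C@H]2CC=C | intermediate
10 | (2S,4S)-4-(tert-butyldimethylsilyloxy)-4-methyl-2-(1,2,4-trioxolan-3-ylmethyl)cyclopentan-1-one | O=C1C[C@@](C)(O[Si](C)(C)C(C)(C)C)C[C@H]1CC2OCOO2 | intermediate
11 | 2-[(1S,4S)-4-(tert-butyldimethylsilyloxy)-4-methyl-2-oxocyclopentyl]acetaldehyde | O=C1C[C@@](C)(O[Si](C)(C)C(C)(C)C)C[C@H]1CC=O | intermediate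
12 | (2S,4S)-2-[2,2-bis(benzyloxy)ethyl]-4-(tert-butyldimethylsilyloxy)-4-methylcyclopentan-1-one | O=C1C[C@@](C)(O[Si](C)(C)C(C)(C)C)C[C@H]1CC(OCc2ccccc2)OCc3ccccc3 | intermediate
13 | 4-methylbenzenesulfonamide | Cc1ccc(cc1)S(N)(=O)=O | starting material
14 | 5-bromopent-1-ene | C=CCCCBr | starting material
15 | 4-methyl-N,N-di(pent-4-en-1-yl)benzenesulfonamide | C=CCCCN(CCCC=C)S(=O)(=O)c1ccc(C)cc1 | intermediate
16 | (Z)-1-(4-methylbenzenesulfonyl)-2,3,4,7,8,9-hexahydro-1H-azonine | O=S(=O)(c1ccc(C)cc1)N2CCC/C=C\CCC2 | intermediate
17 | trans-5,6-dibromo-1-(4-methylbenzenesulfonyl)azonane (racemic; one enantiomer drawn) | Br[C@H]1CCCN(S(=O)(=O)c2ccc(C)cc2)CCC[C@@H]1Br | intermediate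
18 | (E)-5-bromo-1-(4-methylbenzenesulfonyl)-2,3,4,7,8,9-hexahydro-1H-azonine | Br/C1=C/CCCN(S(=O)(=O)c2ccc(C)cc2)CCC1 | intermediate
19 | ring-cis 5-lithio-1-(4-methylbenzenesulfonyl)-2,3,4,7,8,9-hexahydro-1H-azonine | [Li]/C1=C/CCCN(S(=O)(=O)c2ccc(C)cc2)CCC1 | intermediate
20 | dichloro[1-(4-methylbenzenesulfonyl)-2,3,4,7,8,9-hexahydro-1H-azonin-5-yl]cerium | Cl[Ce](Cl)/C1=C/CCCN(S(=O)(=O)c2ccc(C)cc2)CCC1 | intermediate
21 | (1S,2S,4S)-1-alkenylcyclopentanol (see step 11) | C1CCN(S(=O)(=O)c5ccc(C)cc5)CCC/C=C1/[C@]4(O)C[C@@](C)(O[Si](C)(C)C(C)(C)C)C[C@H]4CC(OCc2ccccc2)OCc3ccccc3 | intermediate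
22 | triethylsilyl ether of 21 | C1CCN(S(=O)(=O)c5ccc(C)cc5)CCC/C=C1/[C@]4(O[Si](CC)(CC)CC)C[C@@](C)(O[Si](C)(C)C(C)(C)C)C[C@H]4CC(OCc2ccccc2)OCc3ccccc3 | intermediate
23 | O-benzyl oxocarbenium ion at C7, derived from 22 | C1CCN(S(=O)(=O)c5ccc(C)cc5)CCC/C=C1/[C@]4(O[Si](CC)(CC)CC)C[C@@](C)(O[Si](C)(C)C(C)(C)C)C[C@H]4CC=[O+]Cc2ccccc2 | intermediate
24 | tertiary C16 carbocation after C7–C8 bond formation | CC[Si](CC)(CC)O[C@@]12C[C@@](C)(O[Si](C)(C)C(C)(C)C)C[C@H]1C[C@@H](OCc3ccccc3)[C@@H]4CCCN(S(=O)(=O)c5ccc(C)cc5)CCC[C+]24 | intermediate
25 | (3S,5R,7R,8R,16S) tricyclic C1 ketone, C3 silyloxy, C7 benzyloxy, N12 tosyl | O=C1C[C@@](C)(O[Si](C)(C)C(C)(C)C)C[C@H]2C[C@@H](OCc4ccccc4)[C@@H]3CCCN(S(=O)(=O)c5ccc(C)cc5)CCC[C@@]321 | intermediate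
26 | (1S,3S,5R,7R,8R,16S) amino alcohol | O[C@H]1C[C@@](C)(O[Si](C)(C)C(C)(C)C)C[C@H]2C[C@@H](OCc4ccccc4)[C@@H]3CCCNCCC[C@@]321 | intermediate
27 | N-tert-butoxycarbonyl amino alcohol | O[C@H]1C[C@@](C)(O[Si](C)(C)C(C)(C)C)C[C@H]2C[C@@H](OCc4ccccc4)[C@@H]3CCCN(C(=O)OC(C)(C)C)CCC[C@@]321 | intermediate
28 | N-tert-butoxycarbonyl C1,C3-diol | O[C@H]1C[C@@](C)(O)C[C@H]2C[C@@H](OCc4ccccc4)[C@@H]3CCCN(C(=O)OC(C)(C)C)CCC[C@@]321 | intermediate
29 | C1,C3-diacetate, C7 benzyl ether | CC(=O)O[C@H]1C[C@@](C)(OC(C)=O)C[C@H]2C[C@@H](OCc4ccccc4)[C@@H]3CCCN(C(=O)OC(C)(C)C)CCC[C@@]321 | intermediate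
30 | C1,C3-diacetate, C7 alcohol | CC(=O)O[C@H]1C[C@@](C)(OC(C)=O)C[C@H]2C[C@@H](O)[C@@H]3CCCN(C(=O)OC(C)(C)C)CCC[C@@]321 | intermediate
31 | C1,C3-diacetate, C7 ketone, (1S,3S,5S,8R,16S) | CC(=O)O[C@H]1C[C@@](C)(OC(C)=O)C[C@H]2CC(=O)[C@@H]3CCCN(C(=O)OC(C)(C)C)CCC[C@@]321 | intermediate
32 | C7 trimethylsilyl enol ether (C7=C8) | CC(=O)O[C@H]1C[C@@](C)(OC(C)=O)C[C@H]2CC(O[Si](C)(C)C)=C3CCCN(C(=O)OC(C)(C)C)CCC[C@@]321 | intermediate
33 | N-tert-butoxycarbonyl derivative of the target, (1S,3S,5S,8E,16S) | CC(=O)O[C@H]1C[C@@](C)(OC(C)=O)C[C@H]2CC(=O)/C3=C/CCN(C(=O)OC(C)(C)C)CCC[C@@]321 | intermediate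
34 | CNP0120442.1, (1S,3S,5S,8E,16S) | CC(=O)O[C@H]1C[C@@](C)(OC(C)=O)C[C@H]2CC(=O)/C3=C/CCNCCC[C@@]321 | target

## Step count and least certain steps

Total: 22 steps. Longest linear sequence: 18 steps (steps 1–6 and 11–22); the azonine branch (steps 7–10) joins at step 11.

**Step 13 (key step).** Cation 24 sits in a medium ring, where transannular hydride transfer or proton loss can compete with the 1,2-shift. The trisubstituted alkene beside a quaternary carbinol may also capture 23 slowly, so the ionised acetal is consumed in other ways. The fallback sets out from alcohol 21 and comes back at 25, splitting the event into ring enlargement and a separate closure of ring B. N-Bromosuccinimide forms a bromonium ion on the azonine alkene and triggers a semipinacol shift of C5 to C16, giving bromo ketone F1 (ring A and quaternary C16 formed, bromine on C8). Mild hydrolysis of the acetal (LiBF4, wet MeCN) gives aldehyde F2. Bu3SnH with AIBN then generates the C8 radical, which closes ring B onto the aldehyde carbon in a 5-exo cyclisation to give C7 alcohol F3. Benzylation with benzyl trichloroacetimidate and catalytic CF3SO3H returns to 25, possibly as C7 or C8 stereoisomers, which serve equally because both centres are erased in steps 19 to 21. The C16 configuration is not secured by a cyclic transition state in this variant and would have to be checked at F1.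

**Step 20 (with step 21).** Enolisation toward C6 would lead to the C5=C6 enone in step 21. The fallback sets out from ketone 31 and comes back at 33. PhSeCl in EtOAc selenenylates the ketone through its acid-formed, more substituted enol to give α-phenylselenyl ketone F4 (selenium on C8). Oxidation with H2O2 and pyridine gives the selenoxide, whose syn-elimination can only use a C9 hydrogen.

**Step 14.** Protonation at C1 from the wrong face would give the axial alcohol, and N–S cleavage could lag behind ketone reduction. The fallback sets out from 25 and comes back at 27, fixing C1 by equilibration and not by delivery. The reduction is run to completion whatever the ratio; the axial C1 epimer F5 is carried through carbamate formation to F6. F6 is then equilibrated by reversible hydrogen transfer (Al(OiPr)3 with a little acetone in hot toluene–i-PrOH, Meerwein–Ponndorf–Verley/Oppenauer conditions) toward 27, which lacks the syn-axial hydroxyl–methyl contact.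

**Step 8.** Intermolecular metathesis to dimers and oligomers can outpace closure of the nine-membered ring. The fallback sets out from sulfonamide 13 and comes back at 16. (Z)-Oct-4-ene-1,8-diol F7 (from cycloocta-1,5-diene by mono-ozonolysis and NaBH4 reduction) is converted into dimesylate F8, and 13 is alkylated twice by F8 with Cs2CO3 in DMF under slow addition, the cis double bond pre-organising the chain.

**Step 10 (with step 9).** The elimination may lose regiocontrol (allylic bromide, diene), and the bromination may take a transannular course. The fallback sets out from sulfonamide 13 and comes back at 18, bypassing steps 7–10. 1,8-Dichlorooct-4-yne F9 (from lithiated 5-chloropent-1-yne and 1-bromo-3-chloropropane) is hydrozirconated with Cp2Zr(H)Cl and quenched with N-bromosuccinimide to give (E)-4-bromo-1,8-dichlorooct-4-ene F10, with the alkene geometry fixed by syn addition. 13 is then alkylated twice by F10 (Cs2CO3, NaI, DMF, high dilution).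

## Further compounds

F1 | step 13 | bromo ketone: ring A cyclohexanone with quaternary C16, C8 bromide, dibenzyl acetal arm | O=C1C[C@@](C)(O[Si](C)(C)C(C)(C)C)C[C@@H](CC(OCc2ccccc2)OCc3ccccc3)[C@]14CCCN(S(=O)(=O)c5ccc(C)cc5)CCCC4Br
F2 | step 13 | bromo keto aldehyde | O=C1C[C@@](C)(O[Si](C)(C)C(C)(C)C)C[C@@H](CC=O)[C@]14CCCN(S(=O)(=O)c5ccc(C)cc5)CCCC4Br
F3 | step 13 | tricyclic C1 ketone with free C7 alcohol (C7 and C8 not defined) | O=C1C[C@@](C)(O[Si](C)(C)C(C)(C)C)C[C@H]2CC(O)C3CCCN(S(=O)(=O)c5ccc(C)cc5)CCC[C@@]321
F4 | step 20 | C8 phenylselenyl derivative of ketone 31 | CC(=O)O[C@H]1C[C@@](C)(OC(C)=O)C[C@H]2CC(=O)C3([Se]c4ccccc4)CCCN(C(=O)OC(C)(C)C)CCC[C@@]321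
F5 | step 14 | C1 epimer (axial alcohol) of 26 | O[C@@H]1C[C@@](C)(O[Si](C)(C)C(C)(C)C)C[C@H]2C[C@@H](OCc4ccccc4)[C@@H]3CCCNCCC[C@@]321
F6 | step 14 | C1 epimer of 27 | O[C@@H]1C[C@@](C)(O[Si](C)(C)C(C)(C)C)C[C@H]2C[C@@H](OCc4ccccc4)[C@@H]3CCCN(C(=O)OC(C)(C)C)CCC[C@@]321
F7 | step 8 | (Z)-oct-4-ene-1,8-diol | OCCC/C=C\CCCO
F8 | step 8 | (Z)-oct-4-ene-1,8-diyl dimethanesulfonate | CS(=O)(=O)OCCC/C=C\CCCOS(C)(=O)=O
F9 | step 10 | 1,8-dichlorooct-4-yne | ClCCCC#CCCCCl
F10 | step 10 | (E)-4-bromo-1,8-dichlorooct-4-ene | ClCCC/C(Br)=C\CCCCl
A1 | alternative 1 | cis-hydrindenone with C8 ketone, C16 methyl ester and C1 silyl ether | CC(C)(C)[Si](C)(C)O[C@H]1C=C(C)C[C@H]2CCC(=O)[C@]21C(=O)OC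
A2 | alternative 1 | (E)-1-(tert-butyldimethylsilyloxy)-3-methylbuta-1,3-diene | C=C(C)/C=C/O[Si](C)(C)C(C)(C)C
A3 | alternative 1 | methyl 5-oxocyclopent-1-ene-1-carboxylate | COC(=O)C1=CCCC1=O
A4 | alternative 2 | N-tert-butoxycarbonyl derivative of the target (identical with 33) | CC(=O)O[C@H]1C[C@@](C)(OC(C)=O)C[C@H]2CC(=O)/C3=C/CCN(C(=O)OC(C)(C)C)CCC[C@@]321
A5 | alternative 2 | C8 gem-dichloro ketone with C9 aldehyde on the N-tert-butoxycarbonyl aminopropyl arm | CC(=O)O[C@H]1C[C@@](C)(OC(C)=O)C[C@H]2CC(=O)C(Cl)(Cl)[C@]21CCCN(C(=O)OC(C)(C)C)CCC=O
A6 | alternative 3 | N-benzyl azonane with C11 ethyl ester and C7 methylene | CC(C)(C)[Si](C)(C)O[C@H]1C[C@@](C)(O[Si](C)(C)C(C)(C)C)C[C@H]2CC/C3=C/CC(C(=O)OCC)N(Cc4ccccc4)CCC[C@@]321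
A7 | alternative 3 | fused N-benzyl 2-vinylpiperidine (C8 configuration not defined) | CC(C)(C)[Si](C)(C)O[C@H]1C[C@@](C)(O[Si](C)(C)C(C)(C)C)C[C@H]2CCC3(C=C)N(Cc4ccccc4)CCC[C@@]321
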